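**Plan**
Skeleton labels used below: C1 = CH(O-angeloyl), C2 = CH2, C3 = CH(O-senecioyl), C4 = CMe2, C5 = cyclobutane CH next to C4, C6 = bridgehead CH next to C=O, C7 = C=O, C8 = CH=, C9 = C(Me)=, C10 = second bridgehead CH, C11 = quaternary C(Me).
Retrosynthesis: cut the two ester C–O bonds, trace the enone to a C7 carbinol and C5–H to a C5 tertiary alcohol, open the seven-membered ring at C4–C5 (aldol), then cut C5–C6 and C10–C11 together as an intramolecular ketene–alkene (2+2) cycloaddition; the resulting acyclic, oxygenated farnesoic acid is cut at C7–C8 and C1–C2 (two aldol bonds).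
Forward: chain assembly, then the (2+2) closes the four-membered ring and with it the six-membered ring C6–C11, then a samarium aldol closes the seven-membered ring and creates quaternary C4, then deoxygenation, esterification and enone unveiling.
Enabling feature: in the cyclobutane C5–C6–C11–C10, the one-carbon bridge C5 is bonded to C10, and C10 is joined to C6 by the three-atom chain C9–C8–C7 of the six-membered ring. A ketene C5=C10 therefore meets the trisubstituted alkene C6=C11 at the distance for crossed addition, and the C5 carbonyl it leaves is the handle for attaching C4.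
Stereochemistry: a temporary C7 carbinol (catalyst-controlled vinylogous aldol) steers the cycloaddition by A(1,3) strain and so fixes C6, C10 and C11; C1 comes from a reagent-controlled boron aldol, C3 from an oxazaborolidine reduction, and C5 is enforced by the ring.

Key step: step 10

Remark: the geometry of the C9=C10 double bond in 13–16 is erased in ketene 17; the E isomer is drawn.

**Route**

Step 1
Reactants: 1 2,2-dimethoxyacetaldehyde; 2 2-(triphenyl-λ5-phosphanylidene)propanal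
Product: 3 (2E)-4,4-dimethoxy-2-methylbut-2-enal
Conditions: toluene, 80 °C
Reagents that add atoms: none
Why: Wittig olefination with a formyl-stabilised ylide should give the E trisubstituted alkene (the future C6=C11) under thermodynamic control, the α-branched enal product being less reactive toward the ylide than 1.

Step 2
Reactants: 4 3-hydroxy-3-methylbutan-2-one
Product: 5 2-methyl-3-oxobutan-2-yl benzoate
Conditions: BzCl, pyridine, DMAP (cat.), CH2Cl2, 0 °C to rt
Reagents that add atoms: benzoyl chloride, O=C(Cl)c1ccccc1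
Why: DMAP-catalysed acylation of the tertiary α-hydroxy ketone installs the reductively cleavable group that later defines the regiochemistry of the C4 enolate.

Step 3
Reactants: 5 2-methyl-3-oxobutan-2-yl benzoate; 3 (2E)-4,4-dimethoxy-2-methylbut-2-enal
Product: 7 (5R,6E)-5-hydroxy-8,8-dimethoxy-2,6-dimethyl-3-oxooct-6-en-2-yl benzoate, via boron enolate 6 (not isolated)
Conditions: Ipc2BCl (the antipode that gives the 5R carbinol), Et3N, Et2O, 0 °C; then 3, −78 to −20 °C; H2O2, MeOH, pH 7 buffer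
Reagents that add atoms: none
Why: Boron aldol reaction of a methyl ketone that can enolise only at its methyl group, the isopinocampheyl ligands controlling the new C1 carbinol (re-face attack is required; the R configuration would be confirmed by Mosher analysis, and any minor enantiomer becomes a separable diastereomer after step 7).

Step 4
Reactants: 7 (5R,6E)-5-hydroxy-8,8-dimethoxy-2,6-dimethyl-3-oxooct-6-en-2-yl benzoate
Product: 8 (5R,6E)-5-[(tert-butyldimethylsilyl)oxy]-8,8-dimethoxy-2,6-dimethyl-3-oxooct-6-en-2-yl benzoate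
Conditions: TBSOTf, 2,6-lutidine, CH2Cl2, −78 °C
Reagents that add atoms: tert-butyldimethylsilyl trifluoromethanesulfonate, CC(C)(C)[Si](C)(C)OS(=O)(=O)C(F)(F)F
Why: Silylation of the β-hydroxy ketone under non-nucleophilic base at low temperature should protect C1–OH without retro-aldol or elimination.

Step 5
Reactants: 8 (5R,6E)-5-[(tert-butyldimethylsilyl)oxy]-8,8-dimethoxy-2,6-dimethyl-3-oxooct-6-en-2-yl benzoate
Product: 9 (5R,6E)-5-[(tert-butyldimethylsilyl)oxy]-2,6-dimethyl-3,8-dioxooct-6-en-2-yl benzoate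
Conditions: PPTS (cat.), acetone/H2O, rt
Reagents that add atoms: water, O
Why: Mild acid-catalysed hydrolysis of the α,β-unsaturated dimethyl acetal should release the C7 aldehyde while the silyl ether, the β-silyloxy ketone and the E geometry are retained.

Step 6
Reactants: 10 methyl 3-methylbut-2-enoate
Product: 12 tert-butyl[(1-methoxy-3-methylbuta-1,3-dien-1-yl)oxy]dimethylsilane, via lithium dienolate 11 (not isolated)
Conditions: LDA, THF/DMPU, −78 °C; then TBSCl
Reagents that add atoms: tert-butyl(chloro)dimethylsilane, CC(C)(C)[Si](C)(C)Cl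
Why: γ-Deprotonation to the lithium dienolate and O-silylation give the silyl dienolate needed for the vinylogous Mukaiyama aldol reaction.

Step 7
Reactants: 9 (5R,6E)-5-[(tert-butyldimethylsilyl)oxy]-2,6-dimethyl-3,8-dioxooct-6-en-2-yl benzoate; 12 tert-butyl[(1-methoxy-3-methylbuta-1,3-dien-1-yl)oxy]dimethylsilane
Product: 13 methyl (2E,5S,6E,8R)-11-(benzoyloxy)-8-[(tert-butyldimethylsilyl)oxy]-5-hydroxy-3,7,11-trimethyl-10-oxododeca-2,6-dienoate
Conditions: SiCl4, (S,S)-bisphosphoramide of (S)-N,N'-dimethyl-1,1'-binaphthalene-2,2'-diamine with an N,N'-dimethylpentane-1,5-diamine linker (5 mol %), iPr2NEt (cat.), CH2Cl2, −78 °C; aq. KF/NaHCO3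
Reagents that add atoms: none
Why: Catalytic enantioselective vinylogous Mukaiyama aldol reaction (chiral Lewis base-activated SiCl4), in which the dienolate reacts only through its γ-carbon in a 1,2 sense with the enal and the (S,S)-catalyst is expected to direct si-face attack to give the 5S carbinol (skeleton C7; to be confirmed by Mosher analysis), the ketone and benzoate being inert.

Step 8
Reactants: 13 methyl (2E,5S,6E,8R)-11-(benzoyloxy)-8-[(tert-butyldimethylsilyl)oxy]-5-hydroxy-3,7,11-trimethyl-10-oxododeca-2,6-dienoate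
Product: 14 methyl (2E,5S,6E,8R)-11-(benzoyloxy)-8-[(tert-butyldimethylsilyl)oxy]-3,7,11-trimethyl-10-oxo-5-[(triethylsilyl)oxy]dodeca-2,6-dienoate
Conditions: Et3SiCl, imidazole, DMF, 0 °C
Reagents that add atoms: chlorotriethylsilane, CC[Si](Cl)(CC)CC
Why: Silylation blocks lactonisation of the δ-hydroxy acid and gives a C7 ether that can later be removed in the presence of the C1 tert-butyldimethylsilyl ether.

Step 9
Reactants: 14 methyl (2E,5S,6E,8R)-11-(benzoyloxy)-8-[(tert-butyldimethylsilyl)oxy]-3,7,11-trimethyl-10-oxo-5-[(triethylsilyl)oxy]dodeca-2,6-dienoate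
Product: 15 (2E,5S,6E,8R)-11-(benzoyloxy)-8-[(tert-butyldimethylsilyl)oxy]-3,7,11-trimethyl-10-oxo-5-[(triethylsilyl)oxy]dodeca-2,6-dienoic acid
Conditions: Me3SnOH, 1,2-dichloroethane, 80 °C; dilute HCl work-up
Reagents that add atoms: trimethyltin hydroxide, C[Sn](C)(C)O
Why: Near-neutral methyl ester cleavage with Me3SnOH is chosen because hydroxide would endanger the β-silyloxy ketone (E1cB) and the tertiary benzoate.

Step 10
Reactants: 15 (2E,5S,6E,8R)-11-(benzoyloxy)-8-[(tert-butyldimethylsilyl)oxy]-3,7,11-trimethyl-10-oxo-5-[(triethylsilyl)oxy]dodeca-2,6-dienoic acid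
Product: 18 (1R,4S,5R,7R)-7-[(1R)-4-(benzoyloxy)-1-[(tert-butyldimethylsilyl)oxy]-4-methyl-3-oxopentyl]-7-methyl-2-methylidene-4-[(triethylsilyl)oxy]bicyclo[3.1.1]heptan-6-one, via acid chloride 16 (not isolated), via vinylketene 17 (not isolated)
Conditions: 1-chloro-N,N,2-trimethylprop-1-en-1-amine, CH2Cl2, 0 °C to rt; then slow addition to Et3N, toluene, 110 °C, 0.005 M
Reagents that add atoms: none
Why: Et3N dehydrochlorinates acid chloride 16 at the C9 methyl group to vinylketene 17 (C5=C10), which undergoes a thermal intramolecular ketene–alkene (2+2) cycloaddition with the trisubstituted alkene C6=C11. The closest known reaction type is the intramolecular vinylketene–alkene cycloaddition of 3-methyl-2-enoyl chlorides, which turns geranic- and farnesoic-type chains into 2-methylidenebicyclo[3.1.1]heptan-6-ones. The four-membered ring closes in the crossed mode: the electrophilic ketene carbon C5 bonds to the less substituted alkene carbon C6 (positive charge building on tertiary C11) and C10 then bonds to C11, which also closes the six-membered ring C6–C7–C8–C9–C10–C11 as a bridged bicyclo[3.1.1]heptane and not as the fused bicyclo[3.2.0] isomer. C6 and C10 are held cis by the three-atom tether, and suprafacial addition to the E alkene puts the C11 methyl syn to the C7–C9 bridge and the C1 chain syn to the C5 carbonyl; the absolute sense comes from C7, because A(1,3) strain with the C11 methyl group keeps C7–H next to that methyl and the OSiEt3 group pointing outward, so the tether can reach only one alkene face. The step needs crossed regioselectivity, deprotonation at the methyl group without elimination of the C7 silyloxy group, and suppression of ketene dimerisation; the polarisation of the alkene, the mild amine base and high dilution with slow addition should secure them.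

Step 11
Reactants: 18 (1R,4S,5R,7R)-7-[(1R)-4-(benzoyloxy)-1-[(tert-butyldimethylsilyl)oxy]-4-methyl-3-oxopentyl]-7-methyl-2-methylidene-4-[(triethylsilyl)oxy]bicyclo[3.1.1]heptan-6-one
Product: 19 (1R,2R,3R,7R,8R,11S)-3-[(tert-butyldimethylsilyl)oxy]-7-hydroxy-2,6,6-trimethyl-9-methylidene-11-[(triethylsilyl)oxy]tricyclo[5.4.0.0^{2,8}]undecan-5-one
Conditions: SmI2 (2.5 equiv), THF, −78 to −20 °C; aq. NH4Cl
Reagents that add atoms: none
Why: Reformatsky-type samarium aldol reaction, in which two-electron cleavage of the α-benzoyloxy group gives the trivalent samarium enolate regiospecifically at C4 and this adds to the strained cyclobutanone carbonyl C5 from the only face the C11-bound chain can reach, closing the seven-membered ring and creating quaternary C4.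

Step 12
Reactants: 19 (1R,2R,3R,7R,8R,11S)-3-[(tert-butyldimethylsilyl)oxy]-7-hydroxy-2,6,6-trimethyl-9-methylidene-11-[(triethylsilyl)oxy]tricyclo[5.4.0.0^{2,8}]undecan-5-one
Product: 20 (1R,2R,3R,5R,7R,8R,11S)-3-[(tert-butyldimethylsilyl)oxy]-2,6,6-trimethyl-9-methylidene-11-[(triethylsilyl)oxy]tricyclo[5.4.0.0^{2,8}]undecane-5,7-diol
Conditions: (S)-1-methyl-3,3-diphenyltetrahydro-1H,3H-pyrrolo[1,2-c][1,3,2]oxazaborole (20 mol %), catecholborane, toluene, −78 to −40 °C
Reagents that add atoms: none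
Why: Corey–Bakshi–Shibata reduction, in which the (S)-catalyst distinguishes the quaternary C4 side (large) from the C2 methylene (small) and should give the R carbinol at C3, trans to the C1 silyl ether, while catecholborane at low temperature leaves the 1,1-disubstituted alkene alone.

Step 13
Reactants: 20 (1R,2R,3R,5R,7R,8R,11S)-3-[(tert-butyldimethylsilyl)oxy]-2,6,6-trimethyl-9-methylidene-11-[(triethylsilyl)oxy]tricyclo[5.4.0.0^{2,8}]undecane-5,7-diol; 21 3-methylbut-2-enoyl chloride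
Product: 22 (1R,2R,3R,5R,7R,8R,11S)-3-[(tert-butyldimethylsilyl)oxy]-7-hydroxy-2,6,6-trimethyl-9-methylidene-11-[(triethylsilyl)oxy]tricyclo[5.4.0.0^{2,8}]undecan-5-yl 3-methylbut-2-enoate
Conditions: pyridine, DMAP (cat.), CH2Cl2, 0 °C to rt
Reagents that add atoms: none
Why: Nucleophile-catalysed acylation of the secondary C3 alcohol, the tertiary cyclobutanol being too hindered to compete and pyridine as the only base avoiding deconjugation of the acyl group through a vinylketene.

Step 14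
Reactants: 22 (1R,2R,3R,5R,7R,8R,11S)-3-[(tert-butyldimethylsilyl)oxy]-7-hydroxy-2,6,6-trimethyl-9-methylidene-11-[(triethylsilyl)oxy]tricyclo[5.4.0.0^{2,8}]undecan-5-yl 3-methylbut-2-enoate
Product: 23 methyl (1R,2R,3R,5R,7R,8R,11S)-3-[(tert-butyldimethylsilyl)oxy]-2,6,6-trimethyl-5-[(3-methylbut-2-enoyl)oxy]-9-methylidene-11-[(triethylsilyl)oxy]tricyclo[5.4.0.0^{2,8}]undecan-7-yl oxalate
Conditions: methyl chlorooxoacetate, DMAP, Et3N, CH2Cl2, 0 °C to rt
Reagents that add atoms: methyl chlorooxoacetate, COC(=O)C(Cl)=O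
Why: Acylation of the hindered tertiary alcohol with the small, highly electrophilic oxalyl monoester chloride installs the radical leaving group; no elimination is possible because C4 is quaternary and C6 and C10 are bridgeheads.

Step 15
Reactants: 23 methyl (1R,2R,3R,5R,7R,8R,11S)-3-[(tert-butyldimethylsilyl)oxy]-2,6,6-trimethyl-5-[(3-methylbut-2-enoyl)oxy]-9-methylidene-11-[(triethylsilyl)oxy]tricyclo[5.4.0.0^{2,8}]undecan-7-yl oxalate
Product: 24 (1R,2R,3R,5R,7S,8R,11S)-3-[(tert-butyldimethylsilyl)oxy]-2,6,6-trimethyl-9-methylidene-11-[(triethylsilyl)oxy]tricyclo[5.4.0.0^{2,8}]undecan-5-yl 3-methylbut-2-enoate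
Conditions: Bu3SnH, AIBN (cat.), toluene, 110 °C
Reagents that add atoms: none
Why: Barton–McCombie-type radical deoxygenation of a tertiary alkyl methyl oxalate, in which the C5 cyclobutyl radical takes hydrogen on its only open face because C4 is held in the seven-membered ring, so C5 should form with the required configuration.

Step 16
Reactants: 24 (1R,2R,3R,5R,7S,8R,11S)-3-[(tert-butyldimethylsilyl)oxy]-2,6,6-trimethyl-9-methylidene-11-[(triethylsilyl)oxy]tricyclo[5.4.0.0^{2,8}]undecan-5-yl 3-methylbut-2-enoate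
Product: 25 (1R,2R,3R,5R,7S,8R,11S)-3-[(tert-butyldimethylsilyl)oxy]-11-hydroxy-2,6,6-trimethyl-9-methylidenetricyclo[5.4.0.0^{2,8}]undecan-5-yl 3-methylbut-2-enoate
Conditions: PPTS, MeOH, 0 °C to rt
Reagents that add atoms: none
Why: Acid-catalysed methanolysis should remove the triethylsilyl ether selectively in the presence of the more hindered and far more stable tert-butyldimethylsilyl ether.

Step 17
Reactants: 25 (1R,2R,3R,5R,7S,8R,11S)-3-[(tert-butyldimethylsilyl)oxy]-11-hydroxy-2,6,6-trimethyl-9-methylidenetricyclo[5.4.0.0^{2,8}]undecan-5-yl 3-methylbut-2-enoate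
Product: 27 (1R,2R,3R,5R,7S,8R)-3-[(tert-butyldimethylsilyl)oxy]-2,6,6,9-tetramethyl-11-oxotricyclo[5.4.0.0^{2,8}]undec-9-en-5-yl 3-methylbut-2-enoate, via exocyclic enone 26 (not isolated)
Conditions: Dess–Martin periodinane, NaHCO3, CH2Cl2, rt; then DBU, rt
Reagents that add atoms: none
Why: Dess–Martin oxidation gives the β,γ-unsaturated ketone and base then moves the exocyclic alkene into conjugation through the C8 dienolate, C6 being a bridgehead that cannot enolise so that no stereocentre is at risk.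

Step 18
Reactants: 27 (1R,2R,3R,5R,7S,8R)-3-[(tert-butyldimethylsilyl)oxy]-2,6,6,9-tetramethyl-11-oxotricyclo[5.4.0.0^{2,8}]undec-9-en-5-yl 3-methylbut-2-enoate
Product: 28 (1R,2R,3R,5R,7S,8R)-3-hydroxy-2,6,6,9-tetramethyl-11-oxotricyclo[5.4.0.0^{2,8}]undec-9-en-5-yl 3-methylbut-2-enoate
Conditions: HF·pyridine, pyridine, THF, 0 °C to rt
Reagents that add atoms: none
Why: Buffered acidic fluoride desilylation frees C1–OH while avoiding the 1,3-acyl migration that basic fluoride could cause.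

Step 19
Reactants: 28 (1R,2R,3R,5R,7S,8R)-3-hydroxy-2,6,6,9-tetramethyl-11-oxotricyclo[5.4.0.0^{2,8}]undec-9-en-5-yl 3-methylbut-2-enoate; 29 (2Z)-2-methylbut-2-enoic acid
Product: 31 (1R,2R,3R,5R,7S,8R)-2,6,6,9-tetramethyl-5-[(3-methylbut-2-enoyl)oxy]-11-oxotricyclo[5.4.0.0^{2,8}]undec-9-en-3-yl (2Z)-2-methylbut-2-enoate, via mixed anhydride 30 (not isolated)
Conditions: 2,4,6-trichlorobenzoyl chloride, Et3N, toluene, rt; then 28, 80 °C (no DMAP)
Reagents that add atoms: none
Why: Yamaguchi esterification through the mixed anhydride without DMAP should transfer the angeloyl group with its Z geometry intact and leaves the carbinol configuration unchanged.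

**Compound list**
1 | 2,2-dimethoxyacetaldehyde | COC(OC)C=O | starting material
2 | 2-(triphenyl-λ5-phosphanylidene)propanal | CC(C=O)=P(c1ccccc1)(c1ccccc1)c1ccccc1 | starting material
3 | (2E)-4,4-dimethoxy-2-methylbut-2-enal | COC(OC)/C=C(\C)C=O | intermediate
4 | 3-hydroxy-3-methylbutan-2-one | CC(=O)C(C)(C)O | starting material
5 | 2-methyl-3-oxobutan-2-yl benzoate | CC(=O)C(C)(C)OC(=O)c1ccccc1 | intermediate
6 | 3-(benzoyloxy)-3-methylbut-1-en-2-yl bis(isopinocampheyl)borinate (the structure does not show the hand of the Ipc ligands) | C=C(OB(C1CC2CC(C1C)C2(C)C)C1CC2CC(C1C)C2(C)C)C(C)(C)OC(=O)c1ccccc1 | intermediate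
7 | (5R,6E)-5-hydroxy-8,8-dimethoxy-2,6-dimethyl-3-oxooct-6-en-2-yl benzoate | COC(OC)/C=C(\C)[C@H](O)CC(=O)C(C)(C)OC(=O)c1ccccc1 | intermediate
8 | (5R,6E)-5-[(tert-butyldimethylsilyl)oxy]-8,8-dimethoxy-2,6-dimethyl-3-oxooct-6-en-2-yl benzoate | COC(OC)/C=C(\C)[C@H](O[Si](C)(C)C(C)(C)C)CC(=O)C(C)(C)OC(=O)c1ccccc1 | intermediate
9 | (5R,6E)-5-[(tert-butyldimethylsilyl)oxy]-2,6-dimethyl-3,8-dioxooct-6-en-2-yl benzoate | O=C/C=C(\C)[C@H](O[Si](C)(C)C(C)(C)C)CC(=O)C(C)(C)OC(=O)c1ccccc1 | intermediate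
10 | methyl 3-methylbut-2-enoate | COC(=O)C=C(C)C | starting material
11 | lithium 1-methoxy-3-methylbuta-1,3-dien-1-olate | [Li+].COC([O-])=CC(C)=C | intermediate
12 | tert-butyl[(1-methoxy-3-methylbuta-1,3-dien-1-yl)oxy]dimethylsilane | COC(O[Si](C)(C)C(C)(C)C)=CC(C)=C | intermediate
13 | methyl (2E,5S,6E,8R)-11-(benzoyloxy)-8-[(tert-butyldimethylsilyl)oxy]-5-hydroxy-3,7,11-trimethyl-10-oxododeca-2,6-dienoate | COC(=O)/C=C(\C)C[C@H](O)/C=C(\C)[C@H](O[Si](C)(C)C(C)(C)C)CC(=O)C(C)(C)OC(=O)c1ccccc1 | intermediate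
14 | methyl (2E,5S,6E,8R)-11-(benzoyloxy)-8-[(tert-butyldimethylsilyl)oxy]-3,7,11-trimethyl-10-oxo-5-[(triethylsilyl)oxy]dodeca-2,6-dienoate | COC(=O)/C=C(\C)C[C@H](O[Si](CC)(CC)CC)/C=C(\C)[C@H](O[Si](C)(C)C(C)(C)C)CC(=O)C(C)(C)OC(=O)c1ccccc1 | intermediate
15 | (2E,5S,6E,8R)-11-(benzoyloxy)-8-[(tert-butyldimethylsilyl)oxy]-3,7,11-trimethyl-10-oxo-5-[(triethylsilyl)oxy]dodeca-2,6-dienoic acid | OC(=O)/C=C(\C)C[C@H](O[Si](CC)(CC)CC)/C=C(\C)[C@H](O[Si](C)(C)C(C)(C)C)CC(=O)C(C)(C)OC(=O)c1ccccc1 | intermediate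
16 | acid chloride of 15 | O=C(Cl)/C=C(\C)C[C@H](O[Si](CC)(CC)CC)/C=C(\C)[C@H](O[Si](C)(C)C(C)(C)C)CC(=O)C(C)(C)OC(=O)c1ccccc1 | intermediate
17 | vinylketene: (5S,6E,8R)-11-(benzoyloxy)-8-[(tert-butyldimethylsilyl)oxy]-7,11-dimethyl-3-methylidene-5-[(triethylsilyl)oxy]dodeca-1,6-diene-1,10-dione | O=C=CC(=C)C[C@H](O[Si](CC)(CC)CC)/C=C(\C)[C@H](O[Si](C)(C)C(C)(C)C)CC(=O)C(C)(C)OC(=O)c1ccccc1 | intermediate
18 | (1R,4S,5R,7R)-7-[(1R)-4-(benzoyloxy)-1-[(tert-butyldimethylsilyl)oxy]-4-methyl-3-oxopentyl]-7-methyl-2-methylidene-4-[(triethylsilyl)oxy]bicyclo[3.1.1]heptan-6-one | CC(C)(OC(=O)c1ccccc1)C(=O)C[C@@H](O[Si](C)(C)C(C)(C)C)[C@@]1(C)[C@H]2C(=O)[C@@H]1C(=C)C[C@@H]2O[Si](CC)(CC)CC | intermediate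
19 | (1R,2R,3R,7R,8R,11S)-3-[(tert-butyldimethylsilyl)oxy]-7-hydroxy-2,6,6-trimethyl-9-methylidene-11-[(triethylsilyl)oxy]tricyclo[5.4.0.0^{2,8}]undecan-5-one | C[Si](C)(C(C)(C)C)O[C@@H]1CC(=O)C(C)(C)[C@]2(O)[C@H]3[C@@H](O[Si](CC)(CC)CC)CC(=C)[C@@H]2[C@]31C | intermediate
20 | (1R,2R,3R,5R,7R,8R,11S)-3-[(tert-butyldimethylsilyl)oxy]-2,6,6-trimethyl-9-methylidene-11-[(triethylsilyl)oxy]tricyclo[5.4.0.0^{2,8}]undecane-5,7-diol | C[Si](C)(C(C)(C)C)O[C@@H]1C[C@@H](O)C(C)(C)[C@]2(O)[C@H]3[C@@H](O[Si](CC)(CC)CC)CC(=C)[C@@H]2[C@]31C | intermediate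
21 | 3-methylbut-2-enoyl chloride | CC(C)=CC(Cl)=O | starting material
22 | (1R,2R,3R,5R,7R,8R,11S)-3-[(tert-butyldimethylsilyl)oxy]-7-hydroxy-2,6,6-trimethyl-9-methylidene-11-[(triethylsilyl)oxy]tricyclo[5.4.0.0^{2,8}]undecan-5-yl 3-methylbut-2-enoate | C[Si](C)(C(C)(C)C)O[C@@H]1C[C@@H](OC(=O)C=C(C)C)C(C)(C)[C@]2(O)[C@H]3[C@@H](O[Si](CC)(CC)CC)CC(=C)[C@@H]2[C@]31C | intermediate
23 | methyl (1R,2R,3R,5R,7R,8R,11S)-3-[(tert-butyldimethylsilyl)oxy]-2,6,6-trimethyl-5-[(3-methylbut-2-enoyl)oxy]-9-methylidene-11-[(triethylsilyl)oxy]tricyclo[5.4.0.0^{2,8}]undecan-7-yl oxalate | C[Si](C)(C(C)(C)C)O[C@@H]1C[C@@H](OC(=O)C=C(C)C)C(C)(C)[C@]2(OC(=O)C(=O)OC)[C@H]3[C@@H](O[Si](CC)(CC)CC)CC(=C)[C@@H]2[C@]31C | intermediate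
24 | (1R,2R,3R,5R,7S,8R,11S)-3-[(tert-butyldimethylsilyl)oxy]-2,6,6-trimethyl-9-methylidene-11-[(triethylsilyl)oxy]tricyclo[5.4.0.0^{2,8}]undecan-5-yl 3-methylbut-2-enoate | C[Si](C)(C(C)(C)C)O[C@@H]1C[C@@H](OC(=O)C=C(C)C)C(C)(C)[C@@H]2[C@H]3[C@@H](O[Si](CC)(CC)CC)CC(=C)[C@@H]2[C@]31C | intermediate
25 | (1R,2R,3R,5R,7S,8R,11S)-3-[(tert-butyldimethylsilyl)oxy]-11-hydroxy-2,6,6-trimethyl-9-methylidenetricyclo[5.4.0.0^{2,8}]undecan-5-yl 3-methylbut-2-enoate | C[Si](C)(C(C)(C)C)O[C@@H]1C[C@@H](OC(=O)C=C(C)C)C(C)(C)[C@@H]2[C@H]3[C@@H](O)CC(=C)[C@@H]2[C@]31C | intermediate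
26 | (1R,2R,3R,5R,7S,8R)-3-[(tert-butyldimethylsilyl)oxy]-2,6,6-trimethyl-9-methylidene-11-oxotricyclo[5.4.0.0^{2,8}]undecan-5-yl 3-methylbut-2-enoate | C[Si](C)(C(C)(C)C)O[C@@H]1C[C@@H](OC(=O)C=C(C)C)C(C)(C)[C@@H]2[C@H]3C(=O)CC(=C)[C@@H]2[C@]31C | intermediate
27 | (1R,2R,3R,5R,7S,8R)-3-[(tert-butyldimethylsilyl)oxy]-2,6,6,9-tetramethyl-11-oxotricyclo[5.4.0.0^{2,8}]undec-9-en-5-yl 3-methylbut-2-enoate | C[Si](C)(C(C)(C)C)O[C@@H]1C[C@@H](OC(=O)C=C(C)C)C(C)(C)[C@@H]2[C@H]3C(=O)C=C(C)[C@@H]2[C@]31C | intermediate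
28 | (1R,2R,3R,5R,7S,8R)-3-hydroxy-2,6,6,9-tetramethyl-11-oxotricyclo[5.4.0.0^{2,8}]undec-9-en-5-yl 3-methylbut-2-enoate | O[C@@H]1C[C@@H](OC(=O)C=C(C)C)C(C)(C)[C@@H]2[C@H]3C(=O)C=C(C)[C@@H]2[C@]31C | intermediate
29 | (2Z)-2-methylbut-2-enoic acid (angelic acid) | C/C=C(/C)C(O)=O | starting material
30 | (2Z)-2-methylbut-2-enoic 2,4,6-trichlorobenzoic anhydride | C/C=C(/C)C(=O)OC(=O)c1c(Cl)cc(Cl)cc1Cl | intermediate
31 | (1R,2R,3R,5R,7S,8R)-2,6,6,9-tetramethyl-5-[(3-methylbut-2-enoyl)oxy]-11-oxotricyclo[5.4.0.0^{2,8}]undec-9-en-3-yl (2Z)-2-methylbut-2-enoate | C/C=C(/C)C(=O)O[C@@H]1C[C@@H](OC(=O)C=C(C)C)C(C)(C)[C@@H]2[C@H]3C(=O)C=C(C)[C@@H]2[C@]31C | target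

**Step count and risks**
Total: 19 steps. Longest linear sequence: 17 steps (steps 1, 3–5, 7–19).

Step 10. The cycloaddition may be slowed by the two allylic silyloxy groups flanking the alkene, so that ketene oligomerisation, vinylogous elimination of the C7 silyloxy group, or leakage to the other alkene face takes over. The fallback replaces the ketene by a far more electrophilic keteniminium ion. It sets out from 15: acid chloride 16 is treated with pyrrolidine at −78 °C to give the tertiary amide F1. Tf2O and 2,4,6-collidine in 1,2-dichloroethane at 80 °C activate the amide, vinylogous deprotonation at the C9 methyl gives the vinyl keteniminium triflate, and its intramolecular (2+2) cycloaddition with C6=C11 gives the cyclobutaniminium triflate F2. Hydrolysis with aqueous NaHCO3 returns to the route at 18.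

Step 11. The samarium enolate may be protonated before it closes the congested C4–C5 bond, the aldol addition may revert, or the cyclobutanone may be reduced to a ketyl. The fallback separates enolate formation from ring closure and activates the ketone with a Lewis acid instead. It sets out from 18: SmI2 in the presence of Me3SiCl traps the enolate as the tetrasubstituted trimethylsilyl enol ether F3, and TiCl4 in CH2Cl2 at −78 °C then effects an intramolecular Mukaiyama aldol addition to the cyclobutanone, returning to the route at 19.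

Step 14. Acylation of the very hindered neutral tertiary hydroxyl may stall. The fallback acylates the oxygen at the moment it is formed, as a metal alkoxide, and deoxygenates before the reduction. It sets out from 18: SmI2 as in step 11, then methyl chlorooxoacetate added to the samarium alkoxide in the same flask, gives the tertiary oxalate F4. Bu3SnH/AIBN at high stannane concentration (to outrun a 1,2-acyl shift of the β-keto radical) gives the deoxygenated ketone F5. Oxazaborolidine reduction as in step 12 gives the alcohol F6, and acylation with 21 as in step 13 returns to the route at 24.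

**Further compounds**
F1 | step 10 | 1-[(2E,5S,6E,8R)-11-(benzoyloxy)-8-[(tert-butyldimethylsilyl)oxy]-3,7,11-trimethyl-10-oxo-5-[(triethylsilyl)oxy]dodeca-2,6-dienoyl]pyrrolidine | O=C(/C=C(\C)C[C@H](O[Si](CC)(CC)CC)/C=C(\C)[C@H](O[Si](C)(C)C(C)(C)C)CC(=O)C(C)(C)OC(=O)c1ccccc1)N1CCCC1
F2 | step 10 | pyrrolidinium-1-ylidene analogue of 18 at the cyclobutanone carbon, triflate salt | CC(C)(OC(=O)c1ccccc1)C(=O)C[C@@H](O[Si](C)(C)C(C)(C)C)[C@@]1(C)[C@H]2C(=[N+]3CCCC3)[C@@H]1C(=C)C[C@@H]2O[Si](CC)(CC)CC.[O-]S(=O)(=O)C(F)(F)F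
F3 | step 11 | trimethylsilyl enol ether of the debenzoyloxylated ketone (C3-OSiMe3, C3=C4) | CC(C)=C(O[Si](C)(C)C)C[C@@H](O[Si](C)(C)C(C)(C)C)[C@@]1(C)[C@H]2C(=O)[C@@H]1C(=C)C[C@@H]2O[Si](CC)(CC)CC
F4 | step 14 | methyl oxalate of 19 at the tertiary hydroxyl | C[Si](C)(C(C)(C)C)O[C@@H]1CC(=O)C(C)(C)[C@]2(OC(=O)C(=O)OC)[C@H]3[C@@H](O[Si](CC)(CC)CC)CC(=C)[C@@H]2[C@]31C
F5 | step 14 | (1R,2R,3R,7S,8R,11S)-3-[(tert-butyldimethylsilyl)oxy]-2,6,6-trimethyl-9-methylidene-11-[(triethylsilyl)oxy]tricyclo[5.4.0.0^{2,8}]undecan-5-one | C[Si](C)(C(C)(C)C)O[C@@H]1CC(=O)C(C)(C)[C@@H]2[C@H]3[C@@H](O[Si](CC)(CC)CC)CC(=C)[C@@H]2[C@]31C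
F6 | step 14 | (1R,2R,3R,5R,7S,8R,11S)-3-[(tert-butyldimethylsilyl)oxy]-2,6,6-trimethyl-9-methylidene-11-[(triethylsilyl)oxy]tricyclo[5.4.0.0^{2,8}]undecan-5-ol | C[Si](C)(C(C)(C)C)O[C@@H]1C[C@@H](O)C(C)(C)[C@@H]2[C@H]3[C@@H](O[Si](CC)(CC)CC)CC(=C)[C@@H]2[C@]31C
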